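**Retrosynthetic overview**
1. Target 27 ⇐ 3‑O‑desilylation and 6‑O‑acylation of macrocyclic 6‑ol 25. The ten‑membered carbocycle is closed last, at C6–C7, by intramolecular Nozaki–Hiyama allylation of bromobutenolide–enal 24 (sets C6 and C7, creates the exo‑methylene).
2. Key disconnection C8–O: butenolide 24 ⇐ dienoic acid 23 by catalytic enantioselective 1,4‑bromolactonisation. The lactone ring is formed first; this step sets C8 and installs the allylic bromide.
3. 23 ⇐ alkyne 19 + 2‑bromoacrylic acid (hydroboration/Suzuki, C7–C11).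
4. C3–C4: asymmetric Ni/Cr coupling of enynal 8 with vinyl iodide 15 (sets C3), then C15 acylation and C3 silylation.
5. 8 from silyl diyne 3 (carboalumination/oxirane, sets 1(10)E); 15 from 3,3‑diethoxypropyne (ynoate, hydrostannation/iodination, sets 4E).

Assumption: germacrane numbering is used; the SMILES is read as (3R,6R,7R,8S), 1(10)E,4E, trans‑fused 12,8‑olide.

**Step 1**
Reactants: 1 3‑bromo‑1‑(trimethylsilyl)prop‑1‑yne; 2 ethynylmagnesium bromide
Product: 3 trimethyl(penta‑1,4‑diyn‑1‑yl)silane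
Conditions: CuCl (5 mol%), THF, 0 °C to rt
Reagents that add atoms: none
Why: Cu(I)‑catalysed SN2 coupling of an alkynyl Grignard with a primary propargylic bromide (skipped‑diyne synthesis); the silyl cap suppresses SN2′ attack and differentiates the two alkynes.

**Step 2**
Reactants: 3 trimethyl(penta‑1,4‑diyn‑1‑yl)silane; 4 oxirane
Product: 7 (E)‑4‑methylhept‑3‑en‑6‑yn‑1‑ol, via alkenylalane 5 (not isolated), via silyl enynol 6 (not isolated)
Conditions: Me3Al, Cp2ZrCl2 (25 mol%), (CH2Cl)2, rt; evaporate; n‑BuLi, THF–hexane, −78 °C; oxirane, −78 to 0 °C; aq. work‑up; then K2CO3, MeOH, rt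
Reagents that add atoms: trimethylaluminium, C[Al](C)C
Why: Negishi Zr‑catalysed carboalumination adds Me–Al syn across the terminal alkyne only (silylalkyne inert), which fixes the 1(10)E geometry; the alkenylalanate opens oxirane with retention, and K2CO3/MeOH removes the alkynyl silane.

**Step 3**
Reactants: 7 (E)‑4‑methylhept‑3‑en‑6‑yn‑1‑ol
Product: 8 (E)‑4‑methylhept‑3‑en‑6‑ynal
Conditions: Dess–Martin periodinane, NaHCO3, CH2Cl2, 0 °C; used crude
Reagents that add atoms: none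
Why: Buffered Dess–Martin oxidation gives the β,γ‑unsaturated aldehyde without base‑ or acid‑induced migration of the alkene into conjugation.

**Step 4**
Reactants: 9 3,3‑diethoxyprop‑1‑yne; 10 methyl chloroformate
Product: 12 methyl 4,4‑diethoxybut‑2‑ynoate, via lithium acetylide 11 (not isolated)
Conditions: n‑BuLi, THF, −78 °C; then ClCO2Me
Reagents that add atoms: none
Why: Acylation of a lithium acetylide with a chloroformate; C15 enters at the ester oxidation level and C6 at the aldehyde level, so the two termini stay differentiated.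

**Step 5**
Reactants: 12 methyl 4,4‑diethoxybut‑2‑ynoate
Product: 14 methyl (E)‑4,4‑diethoxy‑2‑iodobut‑2‑enoate, via vinylstannane 13 (not isolated)
Conditions: Bu3SnH, Pd(PPh3)4 (2 mol%), THF, 0 °C; then I2, CH2Cl2, 0 °C
Reagents that add atoms: iodine, II
Why: Pd‑catalysed hydrostannation of an ynoate is syn and places tin α to the ester; iododestannylation proceeds with retention, so I (later C3) is cis to H5 and C15 is cis to C6, which is the 4E geometry of the target.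

**Step 6**
Reactants: 14 methyl (E)‑4,4‑diethoxy‑2‑iodobut‑2‑enoate
Product: 15 (E)‑4,4‑diethoxy‑2‑iodobut‑2‑en‑1‑ol
Conditions: DIBAL‑H (2.2 equiv), CH2Cl2, −78 °C; Rochelle salt; store over a trace of Et3N
Reagents that add atoms: none
Why: DIBAL reduction of the enoate to the allylic alcohol leaves the vinyl iodide and acetal intact; the product is kept acid‑free because the cis CH2OH and acetal would otherwise cyclise.

**Step 7**
Reactants: 8 (E)‑4‑methylhept‑3‑en‑6‑ynal; 15 (E)‑4,4‑diethoxy‑2‑iodobut‑2‑en‑1‑ol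
Product: 16 (2E,4R,6E)‑1,1‑diethoxy‑3‑(hydroxymethyl)‑7‑methyldeca‑2,6‑dien‑9‑yn‑4‑ol
Conditions: CrCl2 (4 equiv), NiCl2 (cat.), chiral oxazoline–sulfonamide ligand (Kishi type), Et3N, THF, rt
Reagents that add atoms: none
Why: Asymmetric Nozaki–Hiyama–Kishi coupling: the alkenyl–Cr(III) species from 15 adds 1,2 to the aldehyde with retention of alkene geometry, and the ligand antipode that delivers the alkenyl group to the Si face sets C3 as R (sense to be confirmed by Mosher analysis on the first run); the amine‑buffered medium tolerates the skipped enyne, free CH2OH and acetal.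

**Step 8**
Reactants: 16 the diol; 17 3‑methylbutanoyl chloride
Product: 18 (2E)‑4,4‑diethoxy‑2‑[(1R,3E)‑1‑hydroxy‑4‑methylhept‑3‑en‑6‑yn‑1‑yl]but‑2‑en‑1‑yl 3‑methylbutanoate
Conditions: 2,4,6‑collidine, CH2Cl2, −78 to −20 °C
Reagents that add atoms: none
Why: Selective acylation of the primary allylic OH over the secondary one installs the C15 isovalerate and removes the hydroxyl that could cyclise onto C6.

**Step 9**
Reactants: 18 the mono‑isovalerate
Product: 19 (2E)‑2‑[(1R,3E)‑1‑{[tert‑butyl(dimethyl)silyl]oxy}‑4‑methylhept‑3‑en‑6‑yn‑1‑yl]‑4,4‑diethoxybut‑2‑en‑1‑yl 3‑methylbutanoate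
Conditions: TBSCl, imidazole, DMAP (cat.), DMF, rt
Reagents that add atoms: tert‑butyldimethylsilyl chloride, CC(C)(C)[Si](C)(C)Cl
Why: Standard silylation; 3‑OH is the only hydroxyl that must stay free in the target, so it is the only one protected.

**Step 10**
Reactants: 19 the silyl ether; 20 2‑bromoacrylic acid
Product: 23 (3E,6E,9R,10E)‑9‑{[tert‑butyl(dimethyl)silyl]oxy}‑6‑methyl‑2‑methylidene‑10‑[(3‑methylbutanoyloxy)methyl]‑12‑oxododeca‑3,6,10‑trienoic acid, via alkenylborane 21 (not isolated), via acetal acid 22 (not isolated)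
Conditions: Cy2BH, THF, 0 °C; 20, Pd(dppf)Cl2 (5 mol%), aq. K3PO4, THF, rt; then 1 M HCl, THF, 0 °C
Reagents that add atoms: water, O
Why: Syn hydroboration of the terminal alkyne (trisubstituted alkenes untouched) gives the (E)‑alkenylborane, Suzuki–Miyaura coupling with the α‑bromoacrylate gives the (E)‑2‑carboxy‑1,3‑diene, and the acidic work‑up hydrolyses the allylic diethyl acetal to the enal.

**Step 11**
Reactants: 23 the dienoic acid enal
Product: 24 [(2E)‑2‑[(1R,3E)‑5‑[(2S)‑4‑(bromomethyl)‑5‑oxo‑2,5‑dihydrofuran‑2‑yl]‑1‑{[tert‑butyl(dimethyl)silyl]oxy}‑4‑methylpent‑3‑en‑1‑yl]‑4‑oxobut‑2‑en‑1‑yl] 3‑methylbutanoate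
Conditions: NBS (1.05 equiv), cinchona‑derived urea catalyst (10 mol%), toluene–CHCl3, −60 °C, dark
Reagents that add atoms: N‑bromosuccinimide, O=C1CCC(=O)N1Br
Why: Proposed new method: catalytic enantioselective 1,4‑bromolactonisation of a 2‑carboxy‑1,3‑diene, in which the catalyst quinuclidine ion‑pairs with the acid and its urea N–H activates NBS, Br+ goes to the terminal CH2 (C13) of the s‑trans diene (giving an allyl cation whose C8 terminus sits next to the carboxylate) and the carboxylate closes the five‑membered ring at C8 on the catalyst‑defined face to give the (S)‑butenolide, while the isolated trisubstituted alkene has no internal nucleophile (reversible bromonium) and the enal alkene is electron‑poor; a 1,2‑adduct (4‑bromo‑3‑methylene lactone) would be an allylic isomer giving the same allylchromium in step 12; closest known reaction type is the cinchona‑urea‑catalysed 1,4‑bromolactonisation of conjugated enynes with NBS and the catalytic asymmetric 1,2‑bromolactonisation of alkenoic acids; the pseudo‑enantiomeric catalyst (quinine or quinidine series) that gives 8S is used.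

**Step 12**
Reactants: 24 the bromobutenolide enal
Product: 25 (3R,6R,7S,8S)‑3‑(tert‑butyldimethylsilyloxy)‑6‑hydroxy‑15‑(3‑methylbutanoyloxy)germacra‑1(10)E,4E,11(13)‑trien‑12,8‑olide (7S is only a CIP change caused by the free 6‑OH)
Conditions: CrCl2 (6 equiv), THF, rt, slow addition to 2 mM; aq. NH4Cl
Reagents that add atoms: none
Why: Intramolecular Nozaki–Hiyama (Barbier‑type) allylation: the allyl–Cr(III) adds through its γ‑carbon C7 to the tethered enal in a chair Zimmerman–Traxler transition state, where the ring holds C8 trans to CH2Cr (E‑crotyl‑like, giving the anti C6–OH/C7–C8 relationship) and C6 bonds to the butenolide face opposite the C8–C9 bond (trans‑fused lactone), so C7 and C6 follow from C8 while the ten‑membered ring and the exo‑methylene form.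

**Step 13**
Reactants: 25 the macrocyclic 6‑ol; 17 3‑methylbutanoyl chloride
Product: 26 (3R,6R,7R,8S)‑3‑(tert‑butyldimethylsilyloxy)‑6,15‑bis(3‑methylbutanoyloxy)germacra‑1(10)E,4E,11(13)‑trien‑12,8‑olide
Conditions: pyridine, DMAP (cat.), CH2Cl2, 0 °C to rt
Reagents that add atoms: none
Why: DMAP‑catalysed acylation of the only free hydroxyl; no stereocentre is touched.

**Step 14**
Reactants: 26 the silyl ether
Product: 27 (3R,6R,7R,8S)‑3‑hydroxy‑6,15‑bis(3‑methylbutanoyloxy)germacra‑1(10)E,4E,11(13)‑trien‑12,8‑olide (target)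
Conditions: HF·pyridine, pyridine, THF, 0 °C to rt
Reagents that add atoms: none
Why: Buffered fluoride desilylation frees 3‑OH without acid strong enough for transannular cyclisation of the germacradiene or base strong enough for acyl migration or Michael addition.

**Compound list**
1 | 3‑bromo‑1‑(trimethylsilyl)prop‑1‑yne | C[Si](C)(C)C#CCBr | starting material
2 | ethynylmagnesium bromide | C#C[Mg]Br | starting material
3 | trimethyl(penta‑1,4‑diyn‑1‑yl)silane | C[Si](C)(C)C#CCC#C | intermediate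
4 | oxirane | C1CO1 | starting material
5 | dimethyl[(E)‑2‑methyl‑5‑(trimethylsilyl)pent‑1‑en‑4‑yn‑1‑yl]alumane | C[Al](C)/C=C(\C)CC#C[Si](C)(C)C | intermediate
6 | (E)‑4‑methyl‑7‑(trimethylsilyl)hept‑3‑en‑6‑yn‑1‑ol | OCC/C=C(\C)CC#C[Si](C)(C)C | intermediate
7 | (E)‑4‑methylhept‑3‑en‑6‑yn‑1‑ol | OCC/C=C(\C)CC#C | intermediate
8 | (E)‑4‑methylhept‑3‑en‑6‑ynal | O=CC/C=C(\C)CC#C | intermediate
9 | 3,3‑diethoxyprop‑1‑yne | CCOC(OCC)C#C | starting material
10 | methyl chloroformate | COC(=O)Cl | starting material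
11 | (3,3‑diethoxyprop‑1‑yn‑1‑yl)lithium | [Li]C#CC(OCC)OCC | intermediate
12 | methyl 4,4‑diethoxybut‑2‑ynoate | CCOC(OCC)C#CC(=O)OC | intermediate
13 | methyl (E)‑4,4‑diethoxy‑2‑(tributylstannyl)but‑2‑enoate | CCCC[Sn](CCCC)(CCCC)/C(C(=O)OC)=C/C(OCC)OCC | intermediate
14 | methyl (E)‑4,4‑diethoxy‑2‑iodobut‑2‑enoate | I/C(C(=O)OC)=C/C(OCC)OCC | intermediate
15 | (E)‑4,4‑diethoxy‑2‑iodobut‑2‑en‑1‑ol | I/C(CO)=C/C(OCC)OCC | intermediate
16 | (2E,4R,6E)‑1,1‑diethoxy‑3‑(hydroxymethyl)‑7‑methyldeca‑2,6‑dien‑9‑yn‑4‑ol | C#CC/C(C)=C/C[C@@H](O)/C(CO)=C/C(OCC)OCC | intermediate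
17 | 3‑methylbutanoyl chloride | CC(C)CC(=O)Cl | starting material
18 | (2E)‑4,4‑diethoxy‑2‑[(1R,3E)‑1‑hydroxy‑4‑methylhept‑3‑en‑6‑yn‑1‑yl]but‑2‑en‑1‑yl 3‑methylbutanoate | C#CC/C(C)=C/C[C@@H](O)/C(COC(=O)CC(C)C)=C/C(OCC)OCC | intermediate
19 | (2E)‑2‑[(1R,3E)‑1‑{[tert‑butyl(dimethyl)silyl]oxy}‑4‑methylhept‑3‑en‑6‑yn‑1‑yl]‑4,4‑diethoxybut‑2‑en‑1‑yl 3‑methylbutanoate | C#CC/C(C)=C/C[C@@H](O[Si](C)(C)C(C)(C)C)/C(COC(=O)CC(C)C)=C/C(OCC)OCC | intermediate
20 | 2‑bromoacrylic acid | C=C(Br)C(=O)O | starting material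
21 | B,B‑dicyclohexyl (E)‑alkenylborane of 19 (boron on C7) | B(C1CCCCC1)(C1CCCCC1)/C=C/C/C(C)=C/C[C@@H](O[Si](C)(C)C(C)(C)C)/C(COC(=O)CC(C)C)=C/C(OCC)OCC | intermediate
22 | (3E,6E,9R,10E)‑9‑{[tert‑butyl(dimethyl)silyl]oxy}‑12,12‑diethoxy‑6‑methyl‑2‑methylidene‑10‑[(3‑methylbutanoyloxy)methyl]dodeca‑3,6,10‑trienoic acid | C=C(C(=O)O)/C=C/C/C(C)=C/C[C@@H](O[Si](C)(C)C(C)(C)C)/C(COC(=O)CC(C)C)=C/C(OCC)OCC | intermediate
23 | (3E,6E,9R,10E)‑9‑{[tert‑butyl(dimethyl)silyl]oxy}‑6‑methyl‑2‑methylidene‑10‑[(3‑methylbutanoyloxy)methyl]‑12‑oxododeca‑3,6,10‑trienoic acid | C=C(C(=O)O)/C=C/C/C(C)=C/C[C@@H](O[Si](C)(C)C(C)(C)C)/C(COC(=O)CC(C)C)=C/C=O | intermediate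
24 | [(2E)‑2‑[(1R,3E)‑5‑[(2S)‑4‑(bromomethyl)‑5‑oxo‑2,5‑dihydrofuran‑2‑yl]‑1‑{[tert‑butyl(dimethyl)silyl]oxy}‑4‑methylpent‑3‑en‑1‑yl]‑4‑oxobut‑2‑en‑1‑yl] 3‑methylbutanoate | BrCC1=C[C@H](C/C(C)=C/C[C@@H](O[Si](C)(C)C(C)(C)C)/C(COC(=O)CC(C)C)=C/C=O)OC1=O | intermediate
25 | (3R,6R,7S,8S)‑3‑(tert‑butyldimethylsilyloxy)‑6‑hydroxy‑15‑(3‑methylbutanoyloxy)germacra‑1(10)E,4E,11(13)‑trien‑12,8‑olide | C=C1C(=O)O[C@H]2C/C(C)=C/C[C@@H](O[Si](C)(C)C(C)(C)C)/C(COC(=O)CC(C)C)=C/[C@@H](O)[C@H]12 | intermediate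
26 | (3R,6R,7R,8S)‑3‑(tert‑butyldimethylsilyloxy)‑6,15‑bis(3‑methylbutanoyloxy)germacra‑1(10)E,4E,11(13)‑trien‑12,8‑olide | C=C1C(=O)O[C@H]2C/C(C)=C/C[C@@H](O[Si](C)(C)C(C)(C)C)/C(COC(=O)CC(C)C)=C/[C@@H](OC(=O)CC(C)C)[C@H]12 | intermediate
27 | (3R,6R,7R,8S)‑3‑hydroxy‑6,15‑bis(3‑methylbutanoyloxy)germacra‑1(10)E,4E,11(13)‑trien‑12,8‑olide | C=C1C(=O)O[C@H]2C/C(C)=C/C[C@@H](O)/C(COC(=O)CC(C)C)=C/[C@@H](OC(=O)CC(C)C)[C@H]12 | target

**Step count**
Total: 14 steps. Longest linear sequence: 11 steps (1–3 then 7–14; the branch 4–6 then 7–14 is also 11).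

**Steps most likely to fail**

Step 11 (the proposed new 1,4‑bromolactonisation). The risks are 1,2‑addition or β‑lactone formation, bromination of the C1=C10 alkene, and low enantioselectivity. The known‑chemistry fallback sets out from alkyne 19 and comes back at 24. Crabbé homologation of 19 (paraformaldehyde, CuBr, i‑Pr2NH, dioxane, reflux) gives the terminal allene (2E)‑2‑[(1R,3E)‑1‑{[tert‑butyl(dimethyl)silyl]oxy}‑4‑methylocta‑3,6,7‑trien‑1‑yl]‑4,4‑diethoxybut‑2‑en‑1‑yl 3‑methylbutanoate F1. Rh(I)/DIOP‑catalysed enantioselective branch‑selective addition of 2‑(bromomethyl)acrylic acid across the allene then forms the C8–O bond and gives the (3S)‑allylic 2‑(bromomethyl)prop‑2‑enoate F2. Ring‑closing metathesis (Grubbs II, CH2Cl2, 40 °C) closes the butenolide to the bromomethylbutenolide diethyl acetal F3, and 1 M HCl/THF at 0 °C unmasks the enal to give 24.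

Step 12 (macrocyclisation). The risks are oligomerisation and formation of the cis‑fused or syn diastereomer. The fallback sets out from 24 and comes back at 25. Pd‑catalysed borylation (B2pin2, Pd2(dba)3, THF) turns the allylic bromide into the allyl pinacolboronate lactone F4, a 2‑(alkoxycarbonyl)allylboronate that does not react with the enal at rt. Its intramolecular allylboration at high dilution (toluene, 60 °C, or cat. TfOH at −40 °C) passes through a closed six‑membered transition state without redox chemistry and gives 25.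

Step 7 (asymmetric Ni/Cr coupling). The risk is low or reversed facial selectivity with this hydroxylated iodide. The fallback sets out from 8 and 15 and comes back at 18. Ligand‑free coupling (CrCl2, cat. NiCl2, DMF) gives the racemic diol F5; selective primary acylation with 17 (collidine, −78 °C) gives the racemic mono‑isovalerate F6; Dess–Martin oxidation gives the enone F7. Corey–Bakshi–Shibata reduction of F7 with (S)‑Me‑CBS and catecholborane at −78 °C (alkenyl as the large group, CH2 as the small one) gives the 3R alcohol 18.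

**Further compounds**
F1 | step 11 | (2E)‑2‑[(1R,3E)‑1‑{[tert‑butyl(dimethyl)silyl]oxy}‑4‑methylocta‑3,6,7‑trien‑1‑yl]‑4,4‑diethoxybut‑2‑en‑1‑yl 3‑methylbutanoate | C=C=CC/C(C)=C/C[C@@H](O[Si](C)(C)C(C)(C)C)/C(COC(=O)CC(C)C)=C/C(OCC)OCC
F2 | step 11 | 2‑(bromomethyl)prop‑2‑enoate of (3S,5E,8R,9E)‑8‑(tert‑butyldimethylsilyloxy)‑11,11‑diethoxy‑5‑methyl‑9‑[(3‑methylbutanoyloxy)methyl]undeca‑1,5,9‑trien‑3‑ol | C=C[C@H](C/C(C)=C/C[C@@H](O[Si](C)(C)C(C)(C)C)/C(COC(=O)CC(C)C)=C/C(OCC)OCC)OC(=O)C(=C)CBr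
F3 | step 11 | [(2E)‑2‑[(1R,3E)‑5‑[(2S)‑4‑(bromomethyl)‑5‑oxo‑2,5‑dihydrofuran‑2‑yl]‑1‑{[tert‑butyl(dimethyl)silyl]oxy}‑4‑methylpent‑3‑en‑1‑yl]‑4,4‑diethoxybut‑2‑en‑1‑yl] 3‑methylbutanoate | BrCC1=C[C@H](C/C(C)=C/C[C@@H](O[Si](C)(C)C(C)(C)C)/C(COC(=O)CC(C)C)=C/C(OCC)OCC)OC1=O
F4 | step 12 | [(2E)‑2‑[(1R,3E)‑1‑{[tert‑butyl(dimethyl)silyl]oxy}‑4‑methyl‑5‑[(2S)‑5‑oxo‑4‑[(4,4,5,5‑tetramethyl‑1,3,2‑dioxaborolan‑2‑yl)methyl]‑2,5‑dihydrofuran‑2‑yl]pent‑3‑en‑1‑yl]‑4‑oxobut‑2‑en‑1‑yl] 3‑methylbutanoate | CC1(C)OB(CC2=C[C@H](C/C(C)=C/C[C@@H](O[Si](C)(C)C(C)(C)C)/C(COC(=O)CC(C)C)=C/C=O)OC2=O)OC1(C)C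
F5 | step 7 | racemic (2E,6E)‑1,1‑diethoxy‑3‑(hydroxymethyl)‑7‑methyldeca‑2,6‑dien‑9‑yn‑4‑ol | C#CC/C(C)=C/CC(O)/C(CO)=C/C(OCC)OCC
F6 | step 7 | racemic (2E)‑4,4‑diethoxy‑2‑[(3E)‑1‑hydroxy‑4‑methylhept‑3‑en‑6‑yn‑1‑yl]but‑2‑en‑1‑yl 3‑methylbutanoate | C#CC/C(C)=C/CC(O)/C(COC(=O)CC(C)C)=C/C(OCC)OCC
F7 | step 7 | (2E)‑4,4‑diethoxy‑2‑[(3E)‑4‑methylhept‑3‑en‑6‑ynoyl]but‑2‑en‑1‑yl 3‑methylbutanoate | C#CC/C(C)=C/CC(=O)/C(COC(=O)CC(C)C)=C/C(OCC)OCC
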